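**Assumptions.** The SMILES is read literally: the decalin is cis-fused (H-5 and C20 on the same face), not the trans fusion of the common labdanes. Of the two antipodes of the ferrocenyl diphosphine, the one that delivers C11 to the required face of C9 is meant; it would be fixed by a scouting run.

Atom labels follow labdane-style numbering: ring A = C1–C5 and C10, ring B = C5–C10, C17 = methyl on C8, C20 = methyl on C10, C11 = first chain carbon on C9. Compound numbers 1–30 are those of the steps and the compound list.

## Analysis of the target

Target 30 is a C30 bicyclic alcohol: a decalin with a gem-dimethyl group on C4, an angular methyl (C20) on C10, a tertiary carbinol at C8 (methyl C17) and a sixteen-carbon (3E,7E)-homofarnesyl chain on C9. Read atom by atom, the descriptors place C20, the chain on C9, C17 and H-5 on one face (β) and the hydroxyl on the other (α), so the ring fusion is cis. The four stereocentres (C5, C8, C9, C10) all sit in ring B; two are fully substituted, and C4 is a further quaternary carbon next to C5. The chain has three trisubstituted alkenes and no stereocentre, so it cannot relay absolute configuration. It is sensitive to protic and Lewis acids (cation–olefin cyclisation), to electrophilic oxidants and to hydrogenation catalysts, and the tertiary alcohol dehydrates in acid. The difficulty is to build the congested array C4–C5–C10–C9–C8 of a cis-decalin as one enantiomer with the polyene on board. The plan rests on one feature: with a carbonyl placed at C7, quaternary C10 (flanked by C9 and C5) is the sp3 carbon of a 4,4-disubstituted cyclohexa-2,5-dienone. In that dienone C10 is prochiral, C9 and C5 are the two enantiotopic β-carbons and C8 is an enolate carbon, so one carbonyl that the target lacks can activate C9, C8 and C5 in turn.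

## Retrosynthetic reasoning

**Removing the C7 oxygen (30 ⇐ 29 ⇐ 28 ⇐ 27).** The target has no functional group near C5, C9 or C10, so a carbonyl is added back at C7. The forward route must then delete it next to a tertiary alcohol. Hydrazone-based reductions would eliminate the α-hydroxyl, so the ketone 27 is reduced to diol 28 and the secondary C7–O bond of thionocarbonate 29 is cleaved by a radical chain, which leaves the alkenes and the C8 carbinol alone.

**C4–C5, ring A (27 ⇐ 26 ⇐ 25 ⇐ 24).** C4 is quaternary and C5 is the β-carbon of the C5=C6–C7=O enone, so the bond is cut as the addition of a tertiary C4 radical to an enone. The radical comes from the carboxyl group of acid 25 through its redox-active ester 26. Because the tether hangs from C10, C4 can only reach the α face of C5, which forces the cis fusion of 27. No other ring-A bond offers this: every polar alternative would have to make a quaternary centre by substitution.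

**C8–O (24 ⇐ 22).** The tertiary hydroxyl is cut as electrophilic oxygen delivered to the C8 enolate of enone 22. It is placed before ring closure on purpose. In 22, C8 is the only enolisable carbon (C10 and the ester α-carbon are quaternary and the enone has no γ-hydrogen), and its α face is not yet the concave face of a cis-decalin. After closure the ketone could also enolise toward C6.

**C9–C11 and C8–C17, the fragment union (22 ⇐ 13 + 20).** Cutting the chain at C9 and the methyl at C8 uncovers the achiral dienone 13 and the Grignard reagent 20. Forward, one catalytic enantioselective conjugate addition must choose one of the two enantiotopic enones and one face, and the resulting enolate 21 is methylated. This puts the whole C16 chain on in a single step and leaves the second enone as the acceptor for ring A.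

**The dienone (13 ⇐ 12 ⇐ 9 + 10; 9 ⇐ 4 + 6; 4 ⇐ 1 + 2; 6 ⇐ 5).** The dienone is the dehydrogenation product of cyclohexenone 12, itself the Robinson annulation product of α-branched aldehyde 9 and butenone 10. Aldehyde 9 is cut at C10–C1 into bromide 4 and the metalloenamine of imine 6, and bromide 4 at C3–C4 into ester 1 and dibromide 2. All stereochemistry in this branch is racemic or absent, so only robust enolate chemistry is needed.

**The chain (20 ⇐ 19 ⇐ 18 ⇐ 16 ⇐ 15 ⇐ 14).** The Grignard reagent comes from bromide 19. The extra carbon is added to farnesol 14 by oxidation to 15, methylenation to 16 and hydroboration of the terminal alkene to 18, none of which touches the E alkenes.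

## Alternatives that were turned down

**Alternative 1:** Ring B is cut at C9–C10 (and transiently C1–C9) as an intramolecular cyclopropanation. Diazoketone A2, made from (R)-α-ionone A3, is decomposed with Cu(acac)2; the C9 carbenoid adds across C10=C1 to give the tricyclic cyclopropyl ketone A1. Reductive opening of C1–C9 gives a C9 enolate that is alkylated with bromide 19, and a methyl nucleophile is added to the C8 ketone.
- For: C5 comes from the chiral pool, and the tether forces C9 onto C10 from the face of C6, so the quaternary centre and the cis fusion need no facial choice. On that point, and on step count, it is stronger than the chosen route.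
- Against: the chain would be attached by alkylating a hindered enolate next to quaternary C10 with an unactivated primary halide, where proton transfer and elimination compete. C9 then sits α to a ketone and is set by equilibration, not by design. The final methyl must enter C8 from the β face, syn to the chain and C20, which is the face a nucleophile avoids. A3 is usually sold as the racemate.
- In its place the chosen route attaches the chain by conjugate addition, keeps C9 non-epimerisable, and sets C8 with the opposite polarity (electrophilic oxygen from the open face).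

**Alternative 2:** Ring B is cut at C5–C6 and C9–C10 as a [4+2] cycloaddition of enal A5 (C5=C10, formyl = C20) with diene A6 under a chiral oxazaborolidinium Lewis acid, giving the angular aldehyde A4.
- For: one step makes the ring and three stereocentres. Suprafacial addition guarantees the cis fusion, the endo mode fixes C9 against C10 and the catalyst fixes the absolute sense. In relative control at C9/C10 it is stronger than the chosen route.
- Against: the dienophile's β-carbon C5 is neopentyl (next to C4) and its α-carbon becomes quaternary, so the cycloaddition is severely hindered. The C8 methyl and the C9 alkyl group of the diene direct regiochemistry in opposite senses. A4 still needs formyl-to-methyl reduction, regio- and face-selective hydration of the C7=C8 alkene, and growth of the chain by fourteen carbons including a new (E)-trisubstituted alkene, which is roughly as many steps again.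
- The chosen route brings in the complete chain, with its geometry already fixed, in the stereodefining step.

**Alternative 3:** Ring B is cut at C5–C6. Xanthate A8 gives, with Bu3SnH and AIBN, a secondary C5 radical that closes 6-endo onto the terminal carbon of the vinyl ketone on C9, giving the C8 ketone A7; methyl addition would finish.
- For: the chain is in place before cyclisation and only one step follows the key step, which is shorter after the key step than the chosen route.
- Against: the C5 radical is planar and flanked by two quaternary carbons, so the ring fusion is not enforced and direct reduction competes with a slow closure. The C13=C14 alkene is within reach of the same radical. A8 already contains the C9/C10 pair, so the hard stereochemical problem is only moved upstream, and C9 is epimerisable α to the vinyl ketone. The final methyl addition has the same wrong-face problem as in Alternative 1.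
- The chosen route fixes C5 by geometry (the tether on C10 reaches one face only) and makes C8 by oxygen transfer.

Key step: step 11

## Route

Step 1
Reactants: 1 methyl isobutyrate; 2 1,3-dibromopropane
Product: 4 methyl 5-bromo-2,2-dimethylpentanoate, via lithium enolate 3 (not isolated)
Conditions: LiN(i-Pr)2 (1.05 equiv), THF, −78 °C; add to 2 (3 equiv), −78 °C → rt
Reagents that add atoms: none
Why: Ester enolate alkylation (SN2) at a primary bromide; the excess of dibromide suppresses double alkylation, and 4 has no α-hydrogen left to react further.

Step 2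
Reactants: 5 propanal
Product: 6 N-cyclohexylpropan-1-imine
Conditions: cyclohexylamine (1.0 equiv), 0 °C, K2CO3 (drying), then distil; use fresh
Reagents that add atoms: cyclohexylamine, NC1CCCCC1
Why: Imine condensation; the imine masks the aldehyde so that its α-carbon can later be alkylated once without self-aldol reaction.

Step 3
Reactants: 6 N-cyclohexylpropan-1-imine; 4 methyl 5-bromo-2,2-dimethylpentanoate
Product: 9 methyl 2,2,6-trimethyl-7-oxoheptanoate (racemic), via lithiated imine 7 (not isolated), via alkylated imine 8 (not isolated)
Conditions: LiN(i-Pr)2 (1.05 equiv), THF, 0 °C; 4, 0 °C → rt; then aq. oxalic acid, rt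
Reagents that add atoms: water, O
Why: Metalloenamine alkylation followed by imine hydrolysis gives the α-methyl aldehyde; the neopentyl ester of 4 is too hindered to compete with the primary bromide.

Step 4
Reactants: 9 methyl 2,2,6-trimethyl-7-oxoheptanoate; 10 but-3-en-2-one
Product: 12 methyl 2,2-dimethyl-5-(1-methyl-4-oxocyclohex-2-en-1-yl)pentanoate (racemic), via keto aldehyde 11 (not isolated)
Conditions: 10 (1.3 equiv), H2SO4 (cat.), toluene, 45 °C then reflux, Dean–Stark
Reagents that add atoms: none
Why: Acid-catalysed Robinson annulation: the enol of the α-branched aldehyde adds to butenone and the keto aldehyde closes by aldol condensation, creating quaternary C10 (racemic here, and the stereocentre disappears in step 5).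

Step 5
Reactants: 12 methyl 2,2-dimethyl-5-(1-methyl-4-oxocyclohex-2-en-1-yl)pentanoate
Product: 13 methyl 2,2-dimethyl-5-(1-methyl-4-oxocyclohexa-2,5-dien-1-yl)pentanoate
Conditions: DDQ (1.5 equiv), 1,4-dioxane, reflux
Reagents that add atoms: none
Why: Quinone dehydrogenation of a 4,4-disubstituted cyclohexenone to the cross-conjugated dienone; the quaternary C10 blocks aromatisation and the product is achiral.

Step 6
Reactants: 14 (2E,6E)-farnesol
Product: 15 (2E,6E)-farnesal
Conditions: PhI(OAc)2 (1.1 equiv), TEMPO (10 mol %), CH2Cl2, rt
Reagents that add atoms: none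
Why: Oxoammonium-mediated oxidation of a primary allylic alcohol stops at the aldehyde and does not isomerise the C2 alkene.

Step 7
Reactants: 15 (2E,6E)-farnesal
Product: 16 (3E,7E)-4,8,12-trimethyltrideca-1,3,7,11-tetraene
Conditions: Ph3PCH3Br (1.2 equiv), n-BuLi (1.15 equiv), THF, 0 °C; then 15, −78 °C → rt
Reagents that add atoms: methyltriphenylphosphonium bromide, C[P+](c1ccccc1)(c1ccccc1)c1ccccc1.[Br-]
Why: Wittig methylenation adds the one extra carbon; the non-basic ylide excess is kept small so the enal is not deconjugated.

Step 8
Reactants: 16 (3E,7E)-4,8,12-trimethyltrideca-1,3,7,11-tetraene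
Product: 18 (3E,7E)-4,8,12-trimethyltrideca-3,7,11-trien-1-ol (homofarnesol), via alkylborane 17 (not isolated)
Conditions: 9-BBN (1.1 equiv), THF, 0 °C → rt; then NaOH, H2O2, 0 °C → rt
Reagents that add atoms: hydrogen peroxide, OO
Why: Hydroboration–oxidation; the bulky borane takes only the monosubstituted terminal alkene, anti-Markovnikov, and leaves the three trisubstituted alkenes and their geometry untouched.

Step 9
Reactants: 18 (3E,7E)-homofarnesol
Product: 19 (3E,7E)-1-bromo-4,8,12-trimethyltrideca-3,7,11-triene (homofarnesyl bromide)
Conditions: CBr4 (1.2 equiv), PPh3 (1.25 equiv), CH2Cl2, 0 °C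
Reagents that add atoms: carbon tetrabromide, BrC(Br)(Br)Br
Why: Appel bromination of a primary alcohol under neutral conditions, which the acid-sensitive polyene tolerates.

Step 10
Reactants: 19 homofarnesyl bromide
Product: 20 (3E,7E)-homofarnesylmagnesium bromide (ethereal solution, titrated, used directly)
Conditions: Mg turnings, I2 (cat.), Et2O, reflux
Reagents that add atoms: magnesium, [Mg]
Why: Grignard formation from a primary homoallylic bromide; diethyl ether is used because coordinating THF would favour the uncatalysed background reaction in step 11.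

Step 11
Reactants: 13 dienone; 20 homofarnesylmagnesium bromide
Product: 22 methyl 5-[(1S,5S,6S)-1,5-dimethyl-4-oxo-6-[(3E,7E)-4,8,12-trimethyltrideca-3,7,11-trien-1-yl]cyclohex-2-en-1-yl]-2,2-dimethylpentanoate, via magnesium enolate 21 (not isolated)
Conditions: CuBr·SMe2 (5 mol %), 1-[2-(diphenylphosphino)ferrocenyl]ethyldicyclohexylphosphine (Josiphos, 6 mol %; the enantiomer that delivers the drawn configuration), t-BuOMe, −78 °C, slow addition of 20 (1.15 equiv); then MeI (5 equiv), DMPU, −78 → 0 °C
Reagents that add atoms: iodomethane, CI
Why: The monovalent copper–diphosphine complex is transmetalated by 20, binds one enone as a π-complex, adds oxidatively to give a trivalent copper σ-alkyl enolate and forms C9–C11 by reductive elimination, leaving the cross-conjugated magnesium enolate 21; with DMPU this is methylated at C8 (C8–C17). The closest known reaction type is the copper/ferrocenyl-diphosphine-catalysed enantioselective conjugate addition of Grignard reagents to cyclic enones, in its desymmetrising form on 4,4-disubstituted cyclohexadienones with enolate trapping. No ring closes. C9 is set by the ligand, which dictates the face of the enone that receives the alkyl group; C10 becomes stereogenic through the choice of enone, and for the wanted isomer this is the enone on which the ligand-preferred face is also the face away from the C10 tether, so that C11 ends up cis to C20. C8 is set by the new chain, the methyl entering anti to it (C17 α), and this centre is reset in step 12. The step needs 1,4- over 1,2-addition (copper catalysis, low temperature, slow addition), single addition (the product stays an enolate until the halide is added), an inert ester (neopentyl) and inert chain alkenes. The weak element is the face choice at the dienone, which rests only on the size difference between a methyl and a CH2 group on C10.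

Step 12
Reactants: 22 enone ester
Product: 24 methyl 5-[(1S,5S,6R)-5-hydroxy-1,5-dimethyl-4-oxo-6-[(3E,7E)-4,8,12-trimethyltrideca-3,7,11-trien-1-yl]cyclohex-2-en-1-yl]-2,2-dimethylpentanoate, via potassium enolate 23 (not isolated)
Conditions: KN(SiMe3)2 (1.3 equiv), THF, −78 → −40 °C; 2-(phenylsulfonyl)-3-phenyloxaziridine (1.5 equiv), −78 °C; aq. NH4Cl
Reagents that add atoms: 2-(phenylsulfonyl)-3-phenyloxaziridine, O=S(=O)(N1OC1c1ccccc1)c1ccccc1
Why: Enolate hydroxylation by oxygen transfer from an N-sulfonyloxaziridine; C8 is the only position that can be deprotonated, since C10 and the ester α-carbon are quaternary. The oxygen should enter from the α face, anti to the C9 chain and to the C10 methyl, giving 8α-OH with C17 β; at this stage the α face carries only the flexible tether.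

Step 13
Reactants: 24 hydroxy enone ester
Product: 25 5-[(1S,5S,6R)-5-hydroxy-1,5-dimethyl-4-oxo-6-[(3E,7E)-4,8,12-trimethyltrideca-3,7,11-trien-1-yl]cyclohex-2-en-1-yl]-2,2-dimethylpentanoic acid
Conditions: LiOH·H2O (6 equiv), THF/H2O 3:1, 50 °C; then 1 M HCl to pH 3, 0 °C
Reagents that add atoms: lithium hydroxide, [Li+].[OH-]
Why: Saponification of a hindered methyl ester; nothing in the ring can epimerise (C8 and C10 are quaternary, C9 is not acidic), and an α-ketol shift would cost the enone its conjugation and is therefore uphill.

Step 14
Reactants: 25 hydroxy enone acid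
Product: 26 1,3-dioxoisoindolin-2-yl 5-[(1S,5S,6R)-5-hydroxy-1,5-dimethyl-4-oxo-6-[(3E,7E)-4,8,12-trimethyltrideca-3,7,11-trien-1-yl]cyclohex-2-en-1-yl]-2,2-dimethylpentanoate
Conditions: N-hydroxyphthalimide (1.2 equiv), i-PrN=C=Ni-Pr (1.2 equiv), DMAP (10 mol %), CH2Cl2, rt
Reagents that add atoms: N-hydroxyphthalimide, O=C1c2ccccc2C(=O)N1O
Why: Carbodiimide esterification to the redox-active ester; the tertiary C8 hydroxyl is too hindered to be acylated.

Step 15
Reactants: 26 redox-active ester
Product: 27 (3S,4R,4aS,8aR)-3-hydroxy-3,4a,8,8-tetramethyl-4-[(3E,7E)-4,8,12-trimethyltrideca-3,7,11-trien-1-yl]octahydronaphthalen-2(1H)-one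
Conditions: Ru(bpy)3(PF6)2 (1 mol %), diethyl 2,6-dimethyl-1,4-dihydropyridine-3,5-dicarboxylate (1.5 equiv), i-Pr2NEt·HBF4 (1 equiv), CH2Cl2 (0.02 M), blue LEDs, rt
Reagents that add atoms: none
Why: Photoredox reductive decarboxylation gives the nucleophilic tertiary C4 radical, which closes 6-exo onto C5 of the enone (intramolecular Giese addition) and closes ring A; the C6 radical is then reduced and protonated. Because the tether is anchored on the α side of C10, C4 can only bond to the α face of C5, so H-5 is β and the fusion cis; high dilution favours closure over premature hydrogen transfer.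

Step 16
Reactants: 27 bicyclic hydroxy ketone
Product: 28 (2S,3S,4R,4aS,8aR)-3,4a,8,8-tetramethyl-4-[(3E,7E)-4,8,12-trimethyltrideca-3,7,11-trien-1-yl]decahydronaphthalene-2,3-diol
Conditions: NaBH4 (2 equiv), MeOH/THF, 0 °C
Reagents that add atoms: none
Why: Borohydride reduction of the ketone; hydride is expected mainly from the α face, away from the axial chain on C9, giving the 7β-alcohol drawn, but either C7 epimer serves because C7 becomes a methylene group.

Step 17
Reactants: 28 diol
Product: 29 O-[(2S,3S,4R,4aS,8aR)-3-hydroxy-3,4a,8,8-tetramethyl-4-[(3E,7E)-4,8,12-trimethyltrideca-3,7,11-trien-1-yl]decahydronaphthalen-2-yl] O-phenyl carbonothioate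
Conditions: PhOC(S)Cl (1.5 equiv), DMAP (3 equiv), MeCN, rt
Reagents that add atoms: O-phenyl chlorothionoformate, S=C(Cl)Oc1ccccc1
Why: Selective thioacylation of the secondary C7 hydroxyl; the tertiary C8 hydroxyl does not react, and in the expected trans-diaxial diol it cannot close a cyclic thionocarbonate.

Step 18
Reactants: 29 thionocarbonate
Product: 30 (1R,2R,4aR,8aS)-2,5,5,8a-tetramethyl-1-[(3E,7E)-4,8,12-trimethyltrideca-3,7,11-trien-1-yl]decahydronaphthalen-2-ol (target)
Conditions: Bu3SnH (2 equiv), AIBN (20 mol %), toluene, 90 °C
Reagents that add atoms: none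
Why: Barton–McCombie deoxygenation: the stannyl radical adds to sulfur, the C7–O bond fragments and the secondary C7 radical takes hydrogen from the stannane faster than it can reach the chain alkenes; a β-hydroxyl is not expelled from a carbon radical, so the C8 carbinol survives.

## Compound list

1 | methyl isobutyrate | COC(=O)C(C)C | starting material
2 | 1,3-dibromopropane | BrCCCBr | starting material
3 | lithium enolate of methyl isobutyrate | COC(O[Li])=C(C)C | intermediate (not isolated)
4 | methyl 5-bromo-2,2-dimethylpentanoate | COC(=O)C(C)(C)CCCBr | intermediate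
5 | propanal | CCC=O | starting material
6 | N-cyclohexylpropan-1-imine | CC/C=N/C1CCCCC1 | intermediate
7 | lithium N-cyclohexyl-N-(prop-1-en-1-yl)amide (lithiated imine) | CC=CN([Li])C1CCCCC1 | intermediate (not isolated)
8 | methyl 7-(cyclohexylimino)-2,2,6-trimethylheptanoate (racemic) | COC(=O)C(C)(C)CCCC(C)C=NC1CCCCC1 | intermediate (not isolated)
9 | methyl 2,2,6-trimethyl-7-oxoheptanoate (racemic) | COC(=O)C(C)(C)CCCC(C)C=O | intermediate
10 | but-3-en-2-one | CC(=O)C=C | starting material
11 | methyl 6-formyl-2,2,6-trimethyl-9-oxodecanoate (racemic) | COC(=O)C(C)(C)CCCC(C)(C=O)CCC(C)=O | intermediate (not isolated)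
12 | methyl 2,2-dimethyl-5-(1-methyl-4-oxocyclohex-2-en-1-yl)pentanoate (racemic) | COC(=O)C(C)(C)CCCC1(C)CCC(=O)C=C1 | intermediate
13 | methyl 2,2-dimethyl-5-(1-methyl-4-oxocyclohexa-2,5-dien-1-yl)pentanoate | COC(=O)C(C)(C)CCCC1(C)C=CC(=O)C=C1 | intermediate
14 | (2E,6E)-farnesol | CC(C)=CCC/C(C)=C/CC/C(C)=C/CO | starting material
15 | (2E,6E)-farnesal | CC(C)=CCC/C(C)=C/CC/C(C)=C/C=O | intermediate
16 | (3E,7E)-4,8,12-trimethyltrideca-1,3,7,11-tetraene | CC(C)=CCC/C(C)=C/CC/C(C)=C/C=C | intermediate
17 | 9-[(3E,7E)-4,8,12-trimethyltrideca-3,7,11-trien-1-yl]-9-borabicyclo[3.3.1]nonane | CC(C)=CCC/C(C)=C/CC/C(C)=C/CCB1C2CCCC1CCC2 | intermediate (not isolated)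
18 | (3E,7E)-4,8,12-trimethyltrideca-3,7,11-trien-1-ol | CC(C)=CCC/C(C)=C/CC/C(C)=C/CCO | intermediate
19 | (3E,7E)-1-bromo-4,8,12-trimethyltrideca-3,7,11-triene | CC(C)=CCC/C(C)=C/CC/C(C)=C/CCBr | intermediate
20 | (3E,7E)-homofarnesylmagnesium bromide | CC(C)=CCC/C(C)=C/CC/C(C)=C/CC[Mg]Br | intermediate (solution, used directly)
21 | bromomagnesium dienolate after conjugate addition (chain on C9 β, C20 β) | CC(C)=CCC/C(C)=C/CC/C(C)=C/CC[C@@H]1[C@@](C)(CCCC(C)(C)C(=O)OC)C=CC(O[Mg]Br)=C1 | intermediate (not isolated)
22 | methyl 5-[(1S,5S,6S)-1,5-dimethyl-4-oxo-6-[(3E,7E)-4,8,12-trimethyltrideca-3,7,11-trien-1-yl]cyclohex-2-en-1-yl]-2,2-dimethylpentanoate | CC(C)=CCC/C(C)=C/CC/C(C)=C/CC[C@@H]1[C@@](C)(CCCC(C)(C)C(=O)OC)C=CC(=O)[C@H]1C | intermediate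
23 | potassium dienolate of 22 (C7–O, C7=C8) | CC(C)=CCC/C(C)=C/CC/C(C)=C/CC[C@@H]1[C@@](C)(CCCC(C)(C)C(=O)OC)C=CC(O[K])=C1C | intermediate (not isolated)
24 | methyl 5-[(1S,5S,6R)-5-hydroxy-1,5-dimethyl-4-oxo-6-[(3E,7E)-4,8,12-trimethyltrideca-3,7,11-trien-1-yl]cyclohex-2-en-1-yl]-2,2-dimethylpentanoate (8α-OH, C17 β) | CC(C)=CCC/C(C)=C/CC/C(C)=C/CC[C@@H]1[C@@](C)(CCCC(C)(C)C(=O)OC)C=CC(=O)[C@@]1(C)O | intermediate
25 | corresponding carboxylic acid of 24 | CC(C)=CCC/C(C)=C/CC/C(C)=C/CC[C@@H]1[C@@](C)(CCCC(C)(C)C(=O)O)C=CC(=O)[C@@]1(C)O | intermediate
26 | N-hydroxyphthalimide ester of 25 | CC(C)=CCC/C(C)=C/CC/C(C)=C/CC[C@@H]1[C@@](C)(CCCC(C)(C)C(=O)ON2C(=O)c3ccccc3C2=O)C=CC(=O)[C@@]1(C)O | intermediate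
27 | (3S,4R,4aS,8aR)-3-hydroxy-3,4a,8,8-tetramethyl-4-[(3E,7E)-4,8,12-trimethyltrideca-3,7,11-trien-1-yl]octahydronaphthalen-2(1H)-one (cis-fused) | CC(C)=CCC/C(C)=C/CC/C(C)=C/CC[C@@H]1[C@@]2(C)CCCC(C)(C)[C@H]2CC(=O)[C@@]1(C)O | intermediate
28 | (2S,3S,4R,4aS,8aR)-3,4a,8,8-tetramethyl-4-[(3E,7E)-4,8,12-trimethyltrideca-3,7,11-trien-1-yl]decahydronaphthalene-2,3-diol (7β-OH expected) | CC(C)=CCC/C(C)=C/CC/C(C)=C/CC[C@@H]1[C@@]2(C)CCCC(C)(C)[C@H]2C[C@H](O)[C@@]1(C)O | intermediate
29 | O-phenyl thionocarbonate of the C7 hydroxyl of 28 | CC(C)=CCC/C(C)=C/CC/C(C)=C/CC[C@@H]1[C@@]2(C)CCCC(C)(C)[C@H]2C[C@H](OC(=S)Oc3ccccc3)[C@@]1(C)O | intermediate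
30 | (1R,2R,4aR,8aS)-2,5,5,8a-tetramethyl-1-[(3E,7E)-4,8,12-trimethyltrideca-3,7,11-trien-1-yl]decahydronaphthalen-2-ol | CC(C)=CCC/C(C)=C/CC/C(C)=C/CC[C@@H]1[C@@]2(C)CCCC(C)(C)[C@H]2CC[C@@]1(C)O | target

## Step count and least certain steps

Total: 18 steps. Longest linear sequence: 13 steps (14 → 30, steps 6–18); the ring branch from 1 is 12 steps.

**Step 11 (key step).** The likely failure is poor diastereofacial discrimination: the catalyst fixes the configuration at C9, but whether the chain ends up cis to C20 or cis to the tether depends only on a methyl-versus-CH2 size difference on a nearly flat dienone. A secondary risk is uncatalysed 1,2-addition.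
Fallback (sets out from 13, returns at 27): ring A is closed first so that the cis-fused bicycle, not the C10 substituents, directs the chain.
- Ester 13 is saponified to the dienone acid F1, converted into its N-hydroxyphthalimide ester F2 and cyclised under the conditions of step 15 onto either of the two equivalent enones, giving the racemic cis-fused bicyclic enone F3.
- F3 is treated with 0.55 equiv of 20 under the chiral copper–Josiphos catalyst (of the sense that gives F4 as drawn) and then with MeI. Only the enantiomer whose convex β face is the catalyst-preferred face should react at a useful rate (a kinetic resolution), giving the bicyclic ketone F4 with the chain cis to C20.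
- F4 is converted into its more substituted silyl enol ether F5 (Me3SiCl, NaI, Et3N, MeCN), cleaved with MeLi to the lithium enolate and oxidised with the oxaziridine of step 12 to reach 27.
- The price is the loss of half of F3 and a C8 oxidation that must be carried out on the bicycle.

**Step 15.** The likely failure is hydrogen transfer from the dihydropyridine to the tertiary C4 radical before the congested C4–C5 bond forms, which would give the uncyclised isopropyl compound.
Fallback (sets out from 25, returns at 27): the free acid is decarboxylated oxidatively with Ir[dF(CF3)ppy]2(dtbbpy)PF6 and K2HPO4 in DMF under blue light. The carboxylate is oxidised by the excited catalyst, no stoichiometric hydrogen donor is present, and the radical persists until it cyclises; the resulting C6 radical is reduced by the catalyst to close the cycle. No new compound is involved.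

**Step 12.** The likely failures are slow removal of the hindered C8 proton, aldol-type capture of the enolate by the sulfonimine by-product, and leakage of oxygen transfer to the β face.
Fallback (sets out from 22, returns at 24): enolisation and oxidation are separated. Me3SiOTf and Et3N convert 22 under soft conditions into the trimethylsilyl dienol ether F6 (only C8 can enolise). One equivalent of dimethyldioxirane at −78 °C epoxidises this most electron-rich double bond ahead of the isolated trisubstituted alkenes (Rubottom oxidation), giving the 8-O-silyl ether F7, and mild aqueous acid releases 24.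

**Step 17 (with step 18).** The likely failures are sluggish thioacylation of the hindered C7 hydroxyl and, if it is forced, closure of a cyclic thionocarbonate by the neighbouring tertiary hydroxyl; on reduction that would cleave the tertiary C8–O bond instead.
Fallback (sets out from 27, returns at 30): the C7 oxygen is removed through an alkene. LiN(SiMe3)2 (2.2 equiv) and N-(5-chloro-2-pyridyl)bis(trifluoromethanesulfonimide) give the C6=C7 enol triflate F8 (C6 is the only enolisable side). Pd(OAc)2, PPh3, Bu3N and HCO2H reduce it to the C6=C7 alkene F9, and RhCl(PPh3)3 under H2 (1 atm) saturates this cis-disubstituted ring alkene in preference to the trisubstituted chain alkenes.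

## Further compounds

F1 | step 11 | 2,2-dimethyl-5-(1-methyl-4-oxocyclohexa-2,5-dien-1-yl)pentanoic acid | CC(C)(CCCC1(C)C=CC(=O)C=C1)C(=O)O
F2 | step 11 | 1,3-dioxoisoindolin-2-yl 2,2-dimethyl-5-(1-methyl-4-oxocyclohexa-2,5-dien-1-yl)pentanoate | CC(C)(CCCC1(C)C=CC(=O)C=C1)C(=O)ON1C(=O)c2ccccc2C1=O
F3 | step 11 | cis-4a,8,8-trimethyl-4a,5,6,7,8,8a-hexahydronaphthalen-2(1H)-one (racemic; the (4aR,8aR) enantiomer that is consumed is drawn) | C1=C[C@@]2(C)CCCC(C)(C)[C@H]2CC1=O
F4 | step 11 | cis-fused 3,4a,8,8-tetramethyl-4-[(3E,7E)-4,8,12-trimethyltrideca-3,7,11-trien-1-yl]octahydronaphthalen-2(1H)-one (chain cis to C20; C8 methyl drawn α, not carried on) | CC(C)=CCC/C(C)=C/CC/C(C)=C/CC[C@@H]1[C@@]2(C)CCCC(C)(C)[C@H]2CC(=O)[C@H]1C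
F5 | step 11 | C7=C8 trimethylsilyl enol ether of F4 | CC(C)=CCC/C(C)=C/CC/C(C)=C/CC[C@@H]1[C@@]2(C)CCCC(C)(C)[C@H]2CC(O[Si](C)(C)C)=C1C
F6 | step 12 | trimethylsilyl dienol ether of 22 (C7–OSiMe3, C7=C8) | CC(C)=CCC/C(C)=C/CC/C(C)=C/CC[C@@H]1[C@@](C)(CCCC(C)(C)C(=O)OC)C=CC(O[Si](C)(C)C)=C1C
F7 | step 12 | 8-O-trimethylsilyl ether of 24 | CC(C)=CCC/C(C)=C/CC/C(C)=C/CC[C@@H]1[C@@](C)(CCCC(C)(C)C(=O)OC)C=CC(=O)[C@@]1(C)O[Si](C)(C)C
F0 | step 15 | none | none
F8 | step 17 | C6=C7 enol triflate of 27 | CC(C)=CCC/C(C)=C/CC/C(C)=C/CC[C@@H]1[C@@]2(C)CCCC(C)(C)[C@H]2C=C(OS(=O)(=O)C(F)(F)F)[C@@]1(C)O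
F9 | step 17 | 6,7-didehydro derivative of 30 (C6=C7 alkene, 8α-OH) | CC(C)=CCC/C(C)=C/CC/C(C)=C/CC[C@@H]1[C@@]2(C)CCCC(C)(C)[C@H]2C=C[C@@]1(C)O
A1 | alternative 1 | tricyclic cyclopropyl ketone (C8 ketone, cyclopropane C1–C9–C10) | O=C1CC[C@@H]2C(C)(C)CC[C@@H]3[C@H]1[C@]23C
A2 | alternative 1 | (R)-1-diazo-4-(2,6,6-trimethylcyclohex-2-en-1-yl)butan-2-one | [N-]=[N+]=CC(=O)CC[C@@H]1C(C)(C)CCC=C1C
A3 | alternative 1 | (R)-α-ionone | CC(=O)/C=C/[C@@H]1C(C)(C)CCC=C1C
A4 | alternative 2 | cis-fused angular aldehyde with C7=C8 alkene and silyl-protected C12 alcohol | CC(C)(C)[Si](C)(C)OCC[C@@H]1[C@@]2(C=O)CCCC(C)(C)[C@H]2CC=C1C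
A5 | alternative 2 | 3,3-dimethylcyclohex-1-ene-1-carbaldehyde | O=CC1=CC(C)(C)CCC1
A6 | alternative 2 | tert-butyl(dimethyl){[(3E)-4-methylhexa-3,5-dien-1-yl]oxy}silane | C=C/C(C)=C/CCO[Si](C)(C)C(C)(C)C
A7 | alternative 3 | cis-fused C8 ketone carrying the full chain | CC(C)=CCC/C(C)=C/CC/C(C)=C/CC[C@@H]1[C@@]2(C)CCCC(C)(C)[C@H]2CCC1=O
A8 | alternative 3 | S-methyl xanthate of the C5 alcohol with the vinyl ketone on C9 (C5 configuration open) | CC(C)=CCC/C(C)=C/CC/C(C)=C/CC[C@@H](C(=O)C=C)[C@@]1(C)CCCC(C)(C)C1OC(=S)SC
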